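Watch the earliest readings first, since they show whether the clock matters in this flask.

| flask | starting complex | incoming ligand | leaving ligand | protic impurity | remark | time |
|---|---|---|---|---|---|---|
| north-west | 2 mM | 0.83 equiv | 1 equiv | 0.60 mM | run made earlier |  |
| south-west | 2 mM | 1.6 equiv | 1 equiv | 0.60 mM | run made earlier |  |
| south | 2 mM | 3.3 equiv | 1 equiv | 0.60 mM | run made earlier |  |
| summer | 2.0 mM | 0.800 equiv | 1.00 equiv | 0.600 mM |  | 6.0 min |
| noon | 2.0 mM | 2.00 equiv | 1.00 equiv | 0.600 mM |  | 6.0 min |
| midnight | 2.0 mM | 3.00 equiv | 1.00 equiv | 0.600 mM |  | 6.0 min |

| run | time / min | complex with one exchanged / % | complex with two exchanged / % |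
|---|---|---|---|
| north-west | 0.667 | 25.2 | 24.6 |
| north-west | 1.33 | 25.1 | 24.6 |
| north-west | 2.00 | 24.9 | 24.6 |
| north-west | 2.50 | 26.1 | 24.5 |
| north-west | 3.00 | 24.9 | 24.3 |
| south-west | 0.250 | 12.8 | 53.7 |
| south-west | 0.833 | 12.7 | 54.1 |
| south-west | 1.33 | 13.2 | 53.6 |
| south-west | 2.00 | 13.0 | 55.0 |
| south-west | 3.00 | 14.0 | 54.4 |
| south | 0.667 | 2.9 | 65.8 |
| south | 1.33 | 3.6 | 66.4 |
| south | 2.00 | 3.9 | 67.0 |
| south | 2.50 | 2.7 | 67.4 |
| south | 3.00 | 3.4 | 67.3 |

(each reading ± 0.5 percentage points)

- the analysis behind the earlier runs scatters by 0.5 percentage points, standard deviation
- a reading or a percentage of leaving ligand counts all its forms, free or not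

- how much complex with one exchanged is there at the end, in percent of the starting complex charged: for each flask in turn (summer, noon, midnight)

Did the clock matter? In the south-west run, complex with two exchanged stood at 53.7% at the first reading, and the last reading lay 0.7 percentage points from it, against a scatter of 0.5 points. I called the settling bound the time of that first south-west reading, 0.250 min, and took that run as settled by then. In the south run, complex with two exchanged lay 1.5 points higher at the last reading than at the first, against the same scatter, so I carried the bound over to the other flasks as an assumption. The asked 6.0 min holds 24.0 such bounds, far longer than the bound, so I treated each flask as an end state (thermodynamic control).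

How much complex could exchange? With [protic impurity] at 0.60 mM against [starting complex] at 2 mM, I took the impurity as claiming complex one for one, a share of 30.0%. That left 70.0%, and the two exchanged complexes in the south run summed to 70.7% at the last reading.

How did that room divide? From the last readings of complex with one exchanged, I expected summer near the north-west 24.9%, noon between the south-west 14.0% and the south 3.4%, and midnight close to the south 3.4%.

The forecast gave 24.5%, 8.3% and 3.9% and began: “The flat time courses show each run is already at equilibrium, so this is an equilibrium estimate.”

The flasks gave 24.9% in summer, 8.15% at noon and 3.76% at midnight, each within the forecast's margin.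

    starting complex + incoming ligand ⇌ leaving ligand + complex with one exchanged (K = 1.70, k = 221 L mol⁻¹ s⁻¹)
    complex with one exchanged + incoming ligand ⇌ leaving ligand + complex with two exchanged (K = 1.39, k = 303 L mol⁻¹ s⁻¹)
    protic impurity + starting complex → quenched substrate (k = 3940 L mol⁻¹ s⁻¹)
    crystals ⇌ leaving ligand, rate k4*(cs4 - [leaving ligand]) while solid is left; crystals form when [leaving ligand] > cs4 (solubility = 0.260 mM, k = 6.99 s⁻¹)

In summer, the relaxation half-life of the step from complex with one exchanged to complex with two exchanged, both ways together and by this step alone at the asked time, was 1.92 s, shorter than the settling bound and short against the 6.0 min. At noon, the forward half-life of complex with one exchanged by that step alone, with the other concentrations as charged, was 0.57 s, also shorter than the bound and short against the 6.0 min, and complex with one exchanged stood at 8.15% after 6.00 min and at 8.15% after 60.0 min.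

(All runs are simulated for substances that don't exist, noise included.)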